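The data stem from a simulated flask on assumed constants, noise included.

At early times, before the first sample of either earlier run, those two flasks must have been changing with the clock, and two of us dispute what their flat later readings say of red at its asked time.

| flask | starting complex | incoming ligand | remark | time |
|---|---|---|---|---|
| east | 2 mM | 0.64 equiv | run made earlier |  |
| north | 2 mM | 2.1 equiv | run made earlier |  |
| grey | 2.0 mM | 1.00 equiv |  | 10 min |
| red | 2.0 mM | 2.00 equiv |  | 10 min |
| amber | 2.0 mM | 3.00 equiv |  | 10 min |

| run | time / min | complex with three exchanged / % | complex with one exchanged / % |
|---|---|---|---|
| east | 2.00 | 7 | 21 |
| east | 4.00 | 5 | 19 |
| east | 5.00 | 9 | 20 |
| east | 8.00 | 8 | 19 |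
| north | 0.500 | 56 | 14 |
| north | 1.33 | 55 | 10 |
| north | 3.00 | 57 | 10 |
| north | 8.00 | 55 | 10 |

(standard deviation of a reading: 1.5 percentage points)

- which of these holds the largest part of the starting complex at the end of grey (complex with two exchanged / complex with three exchanged / starting complex / complex with one exchanged)
- which of these holds the largest part of the starting complex at the end of red (complex with two exchanged / complex with three exchanged / starting complex / complex with one exchanged)
- which of these holds the largest part of the starting complex at the end of amber (complex with two exchanged / complex with three exchanged / starting complex / complex with one exchanged)
- complex with three exchanged at the end of red, in percent of the starting complex charged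



The first of us takes the clock view: the readings of complex with three exchanged in north stay flat from 0.500 min to 8.00 min, and red is charged with 95.2 % of the incoming ligand of north, so red at 10 min should stand on the north plateau, whose mean is 55.8 %.

The second, whose reckoning this is, takes the ledger view: the incoming ligand is the limiting reagent, with 2.00 equiv in red against 3 places on each complex, so a flat reading marks a closed account, and the end of red follows its charge rather than its clock. From the east mean of 7.25 % to the north mean, both of them means of scattered readings, complex with three exchanged gains on average 0.332 of the charge per equivalent of incoming ligand across that span, and this marginal yield is the quantity to carry. Red lies close to north, so the plateau is taken as the large thing and the missing ligand as the small one: the correction is 3.3 percentage points, which puts red at 52.4 %.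

The forecast sides with the ledger by another road, a fit of consecutive steps, holding that “the incoming ligand is used up, and the mixture is a frozen product distribution”. It names starting complex, complex with three exchanged and complex with three exchanged as the largest holders in grey, red and amber, and gives 50 % for red, between 46 % and 54 %, which is lower than my reckoning, while the clock view stands above that range.

The flask gives 51.2 % for red, with starting complex, complex with three exchanged and complex with three exchanged the largest holders in grey, red and amber, as the forecast said.

    starting complex + incoming ligand → leaving ligand + complex with one exchanged (k = 73.0 M⁻¹ s⁻¹)
    complex with one exchanged + incoming ligand → leaving ligand + complex with two exchanged (k = 170 M⁻¹ s⁻¹)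
    complex with two exchanged + incoming ligand → leaving ligand + complex with three exchanged (k = 220 M⁻¹ s⁻¹)
    complex with one exchanged + incoming ligand → over-reaction product (k = 16.0 M⁻¹ s⁻¹)

The ledger view stands: red holds 0 % of its incoming ligand at 5.00 min, and its answer is 51.2 % at 100 min. The clock view has its region at the charge of north: the answer of red has moved by 5 points once its incoming ligand is raised to 2.12 equiv. The neighbour of red charged with 0.500 equiv lies close to east, so the same marginal yield, subtracted from the east mean across that gap, gives 2.60 % of complex with three exchanged, and that neighbour holds 3.99 %.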